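The easy step is to count what goes in, so the flasks, their steps and the questions stand first.

| setting | zeta | gamma | theta | alpha |
|---|---|---|---|---|
| left-handed substrate | 0.050 M | 0.050 M | 0.050 M | 0.050 M |
| reagent | 3.00 equiv (fed, over 15 s) | 3.00 equiv | 3.00 equiv | 3.00 equiv (fed, over 15 s) |
| free catalyst | 0.2 mol% | 0.2 mol% | 0.2 mol% | 0.2 mol% |
| right-handed substrate | 0.050 M | 0.050 M | 0.050 M | 0.050 M |
| temperature | 25 °C | 25 °C |  |  |
| time | 80 s | 80 s | 80 s | 80 s |
| remark | all else is in the flask from the start; the feed brings no volume worth counting | everything together at the start | everything together at the start at −5 °C, warmed to 25 °C at 15 s | the addition at −5 °C, then warmed to 25 °C; the feed brings no volume worth counting |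

    reagent + free catalyst + left-handed substrate → free catalyst + left-handed product (k1 = 39000 L² mol⁻² s⁻¹, Ea1 = 19.0 kJ mol⁻¹)
    reagent + free catalyst + right-handed substrate → free catalyst + right-handed product (k2 = 23000 L² mol⁻² s⁻¹, Ea2 = 15.0 kJ mol⁻¹)
    free catalyst + free catalyst ⇌ resting dimer (K3 = 10000 L mol⁻¹, k3 = 1400 L mol⁻¹ s⁻¹, Ea3 = 44.0 kJ mol⁻¹, ΔH3 = −22.0 kJ mol⁻¹)
    free catalyst → spent catalyst (k4 = 0.031 s⁻¹, Ea4 = 79.0 kJ mol⁻¹)
    (constants at 25 °C)

- free catalyst is single-handed; left-handed substrate and right-handed substrate are mirror images of each other, charged as a racemate, each of them at the stated concentration
- a step written with two of one species runs at k times the square of its concentration and takes two of it each time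
- at 25 °C the constants are as listed, elsewhere as the activation energies and enthalpies make them

- the flask with the highest amount of left-handed product, in percent of the left-handed substrate and right-handed substrate together charged ("all alike" if they lie within 1.5 percentage points) (zeta / gamma / theta / alpha / all alike)
- final left-handed product, as a percentage of the left-handed substrate and right-handed substrate together charged, in zeta
- final left-handed product, as a percentage of the left-handed substrate and right-handed substrate together charged, in gamma
- final left-handed product, as a percentage of the left-handed substrate and right-handed substrate together charged, in theta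
- final left-handed product, as a percentage of the left-handed substrate and right-handed substrate together charged, in alpha

On the left-handed substrate, the catalyst charge comes to 1.00 × 10⁻⁴ M and the reagent charge to 0.150 M. The time scales at 25 °C then form a ladder, reckoned here by hand for the start of gamma.

Left to itself, the catalyst pairs up until 5.00 × 10⁻⁵ M stands free, half of the charge, and the rest sits in the resting dimer, outside the working round. That pairing settles with a half-time of 1.65 s. Next comes the left-handed substrate, with a pseudo-first-order half-life of 2.37 s, longer than that of the pairing. The right-handed substrate follows at 4.02 s. Free catalyst, by its own decay step, has a half-life of 22.4 s, longer than that of the right-handed substrate.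

So the reagent soon nears its floor, the charge less what both substrates take:

floor = 0.150 M − 0.050 M − 0.050 M = 0.0500 M

Now join the two ends. Free catalyst dies at a rate proportional to itself, so free catalyst summed over time can reach the catalyst charge divided by the decay constant, however much of it rests in the dimer:

dose = 1.00 × 10⁻⁴ M ÷ 0.031 s⁻¹ = 3.23 mM·s

left-handed count at the floor = 39000 L² mol⁻² s⁻¹ × 0.0500 M × dose = 6.29

left-handed count at the full charge = 18.9

The count at the floor, the number of e-foldings of left-handed substrate that the catalyst can drive before it is spent, is the reach. A reach of 6.29 leaves 0.185 % of that substrate's charge, which puts the left-handed product near 49.9 % of both substrates together.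

The feed in zeta lasts 0.671 of a catalyst half-life, so part of the dose there passes at lower reagent. Theta and alpha begin at −5 °C, where the left-handed constant over the decay constant is larger by a factor of 15.0, so cold time costs less catalyst per turnover. This reckoning therefore expects gamma near 49.9 % and the others within 1.5 percentage points of it.

The forecast says 50 % for zeta, 50 % for gamma, 50 % for theta and 50 % for alpha, and so all alike: “Kinetic resolution is therefore lost, and feed or cooling changes nothing.” Its left-handed exponent of 35 differs from the 6.29 to 18.9 reckoned here, though both point to the same end.

The flasks give 49.8 % in zeta, 49.9 % in gamma, 49.9 % in theta and 49.9 % in alpha, so the answer is all alike. In gamma at 80.0 s, 77.5 % of the catalyst is spent and 0.18 % of the left-handed charge remains, a count of 6.32 against the reach of 6.29. A repeat of gamma at 50 °C has its constants' ratio scaled by 0.154, so its count lies between 0.967 and 2.90, leaving between 38.0 % and 5.50 %; that flask keeps 15 % of its left-handed charge and makes 42.7 % of left-handed product.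

All constants were chosen freely, and the outcome is calculated.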